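A leftover stands in the earlier runs: 20.0 min into the beta run, with the feed over, 45.7% of the charge is neither target nor substrate, so a second way out of the substrate runs beside the catalyst.

| flask | substrate | gas | free catalyst | remark | time |
|---|---|---|---|---|---|
| epsilon | 0.40 M (fed, over 15 min) | 160 mM (held) | 20 mM | run made earlier; the fed solution adds 0.10 times the starting volume |  |
| beta | 0.59 M (fed, over 15 min) | 160 mM (held) | 20 mM | run made earlier; the fed solution adds 0.10 times the starting volume |  |
| zeta | 0.79 M (fed, over 15 min) | 160 mM (held) | 10 mM | run made earlier; the fed solution adds 0.10 times the starting volume |  |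
| flask | 0.79 M (fed, over 15 min) | 160 mM (held) | 20 mM | the fed solution adds 0.10 times the starting volume | 30 min |

| run | time / min | target / % | substrate / % |
|---|---|---|---|
| epsilon | 1.50 | 1.6 | 9.0 |
| epsilon | 5.00 | 9.0 | 22.7 |
| epsilon | 8.00 | 20.7 | 27.2 |
| epsilon | 12.0 | 33.5 | 32.8 |
| epsilon | 20.0 | 50.7 | 12.9 |
| beta | 1.50 | 1.5 | 7.2 |
| beta | 5.00 | 8.8 | 22.8 |
| beta | 8.00 | 16.5 | 29.3 |
| beta | 12.0 | 28.8 | 35.3 |
| beta | 20.0 | 42.3 | 12.0 |
| zeta | 1.50 | 0.1 | 7.1 |
| zeta | 5.00 | 5.3 | 27.0 |
| zeta | 8.00 | 9.5 | 39.5 |
| zeta | 12.0 | 10.2 | 52.7 |
| zeta | 20.0 | 16.7 | 39.8 |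

(each reading ± 1 percentage point)

- charges are per starting volume, the dose included; the dosed solution carries all of it
- the numbers in the tables scatter by 1 percentage point (one standard deviation)
- at the start none of the gas is in solution
- percentages count the whole charge, also what has not yet gone in

1. amount of target in percent of the substrate charged, at 3.0 min, 10 min, 20 min and 30 min

12.5 is the target made per catalyst in the beta run by that reading, and the zeta run, with half the catalyst, gives 13.2, although their charges per catalyst stand at 29.5 and 79.0. The quantity carried here is therefore the turnover count, the target fraction times the charge over the catalyst (a turnover number at a fixed reading time), taken as the mean of these two readings, 12.8. The flask lies between those runs with 39.5 charge per catalyst, so this reckoning puts its target at 32.5% at 20 min, below the forecast's value for that time.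

The forecast gives 3.8%, 19%, 35% and 42%, and for the last stretch it expects that “remaining substrate (about 30%) splits mostly to the side loss”.

The flask gives 3.65%, 19.8%, 33.6% and 37.5%, so the forecast stands within its margin; substrate, the limiting reagent, is down to 1.08% at 30 min, and target still reads 37.9% after 300 min.

    catalyst intermediate C → catalyst intermediate D (k = 0.680 s⁻¹)
    substrate + target → side product (k = 0.00580 L mol⁻¹ s⁻¹)
    substrate + free catalyst ⇌ catalyst intermediate A (K = 2.00 L mol⁻¹, k = 0.640 L mol⁻¹ s⁻¹)
    catalyst intermediate B → released group + catalyst intermediate C (k = 0.230 s⁻¹)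
    partner + catalyst intermediate A ⇌ catalyst intermediate B (K = 4.20 L mol⁻¹, k = 2.90 L mol⁻¹ s⁻¹)
    gas ⇌ partner, rate k6*(csat - [partner]) (kL = 0.100 s⁻¹)
    catalyst intermediate D → free catalyst + target (k = 0.540 s⁻¹)

The flask's target at 20 min amounts to 13.3 turnovers per catalyst, beside the 12.8 carried from the earlier runs, and with twice the free catalyst the flask gives 56.5% target, which is 11.2 turnovers against 14.8 here. At 30.0 min this flask uses substrate 7.3 times as fast by the forward step onto free catalyst alone as by its reaction with target, and by that time side product, in which each unit counts as two, has gathered to 61.4% beside 37.5% target.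

(The readings are simulated from invented constants; noise was put on by code.)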